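**Strategy.** The trimer is cut at the C4–O–C4 ether and at the C4–C8 bond into three benzyl-protected flavan-3-ols. The pyran ring (ring C) of the middle unit, and with the same material of the upper unit, is made by closing its C2–C3 bond. C2 carries the ring oxygen O1 and the catechol ring B, so it is traced back to the carbonyl carbon of an aryl benzoate; C3 and C4 come from an ortho allyl group. One titanium-mediated olefin–ester ring-closing metathesis converts this open ester into the flat 2-aryl-4H-chromene, whose C2=C3 enol ether then takes up both stereocentres by asymmetric hydroboration. DDQ and Lewis acid chemistry at C4 joins the units.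

Key step: step 4

Assumption: (+)-epicatechin (2S,3S), 3,5-bis(benzyloxy)phenol and 3,4-bis(benzyloxy)benzoic acid are taken as catalogue compounds; flavan atoms are numbered O1, C2, C3, C4, C4a, C5 to C8, C8a (ring A phloroglucinol ring, ring B catechol ring, ring C pyran ring), and the three flavan units are called upper, middle and lower (the ether-linked 2S,3S unit).

Step 1
Reactants: 1 3,5-bis(benzyloxy)phenol
Product: 2 1-(allyloxy)-3,5-bis(benzyloxy)benzene
Conditions: allyl bromide, K2CO3, acetone, reflux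
Reagents that add atoms: allyl bromide, C=CCBr
Why: Williamson etherification of the single free phenol under mild carbonate base, with no stereocentre involved.

Step 2
Reactants: 2 1-(allyloxy)-3,5-bis(benzyloxy)benzene
Product: 3 2-allyl-3,5-bis(benzyloxy)phenol
Conditions: PhNEt2, 200 °C
Reagents that add atoms: none
Why: Aromatic Claisen rearrangement ([3,3]-sigmatropic shift) moves the allyl group to one of the two equivalent ortho carbons, so one regioisomer should form and the aryl benzyl ethers tolerate the heat.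

Step 3
Reactants: 3 2-allyl-3,5-bis(benzyloxy)phenol; 4 3,4-bis(benzyloxy)benzoic acid
Product: 5 2-allyl-3,5-bis(benzyloxy)phenyl 3,4-bis(benzyloxy)benzoate
Conditions: EDC·HCl, DMAP (cat.), CH2Cl2, rt
Reagents that add atoms: none
Why: Steglich esterification (carbodiimide activation, DMAP acyl transfer) acylates the phenol under neutral conditions that leave the allyl group and the benzyl ethers untouched.

Step 4
Reactants: 5 2-allyl-3,5-bis(benzyloxy)phenyl 3,4-bis(benzyloxy)benzoate
Product: 7 5,7-bis(benzyloxy)-2-[3,4-bis(benzyloxy)phenyl]-4H-chromene, via dichlorotitanium alkylidene 6 (not isolated)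
Conditions: TiCl4, TMEDA, Zn, PbCl2 (cat.), CH3CHBr2, THF/CH2Cl2, 0 → 65 °C
Reagents that add atoms: none
Why: The low-valent titanium ethylidene formed in situ from CH3CHBr2, Zn and TiCl4 first exchanges with the terminal alkene of 5 (alkene metathesis, loss of propene) to give alkylidene 6, whose Ti=C3 unit adds across the ester C2=O to an oxatitanacyclobutane that cycloreverts to the C2=C3 enol ether and a titanium oxo species. The closest known reaction type is the Takai–Utimoto ester alkylidenation in its ring-closing olefin–ester metathesis (olefinic ester cyclization) form, which is established for six- and seven-membered cyclic enol ethers. The pyran ring closes in a 6-exo mode at the ester carbonyl (the carbonyl oxygen stays outside the new ring and is lost to titanium), and the C2–C3 bond is the only ring bond formed. No stereocentre is created; the planar enol ether hands C2 and C3 over to the reagent-controlled hydroboration of step 5. The step needs alkene exchange to come before simple ethylidenation of the carbonyl and the acid-labile enol ether to survive: the unhindered monosubstituted allyl group, the rigid ortho tether that holds the new alkylidene five atoms from the carbonyl carbon, and the TMEDA-buffered aprotic medium should secure this, while aryl benzyl ethers are inert to the reagent.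

Step 5
Reactants: 7 5,7-bis(benzyloxy)-2-[3,4-bis(benzyloxy)phenyl]-4H-chromene
Product: 9 (2R,3S)-5,7,3',4'-tetra-O-benzylcatechin, via (2S,3S)-flavan-3-yl(isopinocampheyl)borane 8 (not isolated)
Conditions: IpcBH2 (from (+)-α-pinene), THF, −25 °C; then NaOH, H2O2, 0 °C → rt
Reagents that add atoms: hydrogen peroxide, OO (monoisopinocampheylborane, [BH2][C@@H]1C[C@@H]2C[C@H]([C@H]1C)C2(C)C, ends up only in intermediate 8)
Why: Brown asymmetric hydroboration–oxidation adds H and B syn with boron at C3 (β to the enol-ether oxygen, remote from the aryl-bearing C2), so oxidation with retention gives the 2,3-trans alcohol, and the isopinocampheyl group selects the alkene face, the reagent from (+)-α-pinene being expected to give 2R,3S by analogy with 1-arylcycloalkenes (its antipode is used should the first run show the opposite sense; crystallisation of 9 should raise the enantiomeric purity).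

Step 6
Reactants: 9 (2R,3S)-5,7,3',4'-tetra-O-benzylcatechin
Product: 10 (2R)-5,7,3',4'-tetra-O-benzylflavan-3-one
Conditions: Dess–Martin periodinane, CH2Cl2, rt
Reagents that add atoms: none
Why: Dess–Martin oxidation of the secondary alcohol under neutral conditions should give the ketone without epimerising the adjacent benzylic C2, and the crude ketone is reduced at once.

Step 7
Reactants: 10 (2R)-5,7,3',4'-tetra-O-benzylflavan-3-one
Product: 11 (2R,3R)-5,7,3',4'-tetra-O-benzylepicatechin
Conditions: L-Selectride (LiBH(s-Bu)3), LiBr, THF, −78 °C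
Reagents that add atoms: none
Why: Diastereoselective ketone reduction in which the bulky trialkylborohydride attacks C3 from the face opposite the C2 aryl group, placing the new hydroxyl cis to the aryl, the established passage from the catechin to the epicatechin series.

Step 8
Reactants: 11 (2R,3R)-5,7,3',4'-tetra-O-benzylepicatechin (one part of the batch)
Product: 12 4β-(2-ethoxyethoxy)-5,7,3',4'-tetra-O-benzylepicatechin (2,3-cis, 3,4-trans)
Conditions: DDQ, 2-ethoxyethanol, CH2Cl2, rt
Reagents that add atoms: 2-ethoxyethanol, CCOCCO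
Why: DDQ-mediated oxidative C–H alkoxylation, in which hydride abstraction from C4 gives a cation stabilised by the 5,7-dialkoxy ring A and the alcohol adds from the β face, trans to the 3-hydroxyl and the 2-aryl group.

Step 9
Reactants: 12 4β-(2-ethoxyethoxy)-5,7,3',4'-tetra-O-benzylepicatechin; 11 (2R,3R)-5,7,3',4'-tetra-O-benzylepicatechin (4 equiv, excess recovered)
Product: 13 octa-O-benzyl procyanidin B2, that is tetra-O-benzylepicatechin-(4β→8)-tetra-O-benzylepicatechin
Conditions: TMSOTf (0.1 equiv), CH2Cl2, −78 °C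
Reagents that add atoms: none
Why: Lewis acid-promoted Friedel–Crafts coupling of a flavan-4-yl cation, in which C8 of 11 (less hindered than C6) attacks the cation from 12 on the β face to give the 3,4-trans 4β→8 bond, the excess of 11 suppressing self-condensation of 12.

Step 10
Reactants: 14 (+)-epicatechin, (2S,3S)
Product: 15 (2S,3S)-5,7,3',4'-tetra-O-benzylepicatechin
Conditions: benzyl bromide, K2CO3, DMF, 0 °C → rt
Reagents that add atoms: benzyl bromide, BrCc1ccccc1
Why: Williamson etherification of the four phenols with carbonate base leaves the aliphatic 3-hydroxyl free and should not disturb C2.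

Step 11
Reactants: 15 (2S,3S)-5,7,3',4'-tetra-O-benzylepicatechin
Product: 16 (2S,3S)-3-O-(tert-butyldimethylsilyl)-5,7,3',4'-tetra-O-benzylepicatechin
Conditions: TBSOTf, 2,6-lutidine, CH2Cl2, 0 °C
Reagents that add atoms: tert-butyldimethylsilyl triflate, CC(C)(C)[Si](C)(C)OS(=O)(=O)C(F)(F)F
Why: Silylation of the hindered secondary alcohol with the silyl triflate blocks O3 as a nucleophile for step 16 and provides the axial group that steers the reduction in step 14.

Step 12
Reactants: 16 (2S,3S)-3-O-(tert-butyldimethylsilyl)-5,7,3',4'-tetra-O-benzylepicatechin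
Product: 17 4-hydroxy derivative of 16 with the 4-hydroxyl trans to O3 (2,3-cis, 3,4-trans)
Conditions: DDQ, CH2Cl2/H2O, rt
Reagents that add atoms: water, O
Why: DDQ benzylic oxidation (hydride abstraction at C4, capture of the cation by water anti to the 3-silyloxy group) installs the C4 oxygen, and the C4 configuration does not matter because step 13 erases it.

Step 13
Reactants: 17 4-hydroxy derivative of 16
Product: 18 (2S,3R)-3-O-(tert-butyldimethylsilyl)-5,7,3',4'-tetra-O-benzylflavan-3-ol-4-one (2,3-cis)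
Conditions: Dess–Martin periodinane, NaHCO3, CH2Cl2, rt
Reagents that add atoms: none
Why: Dess–Martin oxidation of the benzylic alcohol to the aryl ketone under buffered neutral conditions should not epimerise the base-sensitive 2,3-cis dihydroflavonol.

Step 14
Reactants: 18 (2S,3R)-3-O-(tert-butyldimethylsilyl)-5,7,3',4'-tetra-O-benzylflavan-3-ol-4-one
Product: 19 all-cis 4-ol: (2S,3S)-3-O-(tert-butyldimethylsilyl)-5,7,3',4'-tetra-O-benzylepicatechin-4-ol with the 4-hydroxyl cis to O3 and to the 2-aryl group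
Conditions: L-Selectride (LiBH(s-Bu)3), THF, −78 °C
Reagents that add atoms: none
Why: Diastereoselective hydride reduction in which, in the half-chair with equatorial 2-aryl and axial 3-silyloxy groups, the hydride comes from the face opposite the axial silyloxy group, so the new hydroxyl should end up cis to O3 and to the aryl group.

Step 15
Reactants: 19 all-cis 4-ol
Product: 20 6,8-dibromo derivative of 19
Conditions: NBS (2.1 equiv), CH2Cl2, −78 → 0 °C, dark
Reagents that add atoms: N-bromosuccinimide, O=C1CCC(=O)N1Br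
Why: Electrophilic aromatic bromination of the most electron-rich ring A at C8 and C6 caps both nucleophilic carbons and makes the ring harder to oxidise, so that in step 16 the alcohol should survive DDQ and react only through oxygen.

Step 16
Reactants: 13 octa-O-benzyl procyanidin B2; 20 6,8-dibromo all-cis 4-ol (3 equiv, excess recovered)
Product: 21 protected trimer: the lower unit of 13 carries at C4 (β, trans to its 3-hydroxyl) the ether oxygen bound to C4 of the 6,8-dibromo-3-O-silyl-tetra-O-benzyl (2S,3S) all-cis unit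
Conditions: DDQ (1.2 equiv), 4 Å molecular sieves, CH2Cl2, 0 °C → rt
Reagents that add atoms: none
Why: DDQ-mediated oxidative etherification (cross-dehydrogenative C–O coupling, the reaction type of step 8 with a secondary alcohol), in which hydride abstraction at the only C4 methylene of 13 gives the cation and the 4-hydroxyl of 20 adds on the β face trans to the 3-hydroxyl, while C4 of 20 keeps its configuration because its C–O bond is not broken.

Step 17
Reactants: 21 protected trimer
Product: 22 dodeca-O-benzyl dibromo trimer with the three 3-hydroxyls free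
Conditions: TBAF, AcOH, THF, rt → 40 °C
Reagents that add atoms: none
Why: Fluoride-induced desilylation (driven by Si–F bond formation) under acetic acid buffering frees the 3-hydroxyl of the lower unit without touching benzyl ethers, aryl bromides or the ether bridge.

Step 18
Reactants: 22 dodeca-O-benzyl dibromo trimer
Product: 23 CNP0310719.1, epicatechin-(4β→8)-epicatechin whose lower C4 (β) is ether-linked to C4 of all-cis (2S,3S)-flavan-3,4-diol
Conditions: H2 (1 atm), Pd(OH)2/C, Et3N, THF/MeOH/H2O, rt, stopped at full debenzylation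
Reagents that add atoms: none
Why: Catalytic hydrogenolysis cleaves the twelve aryl benzyl ethers and both aryl C–Br bonds, which should react much faster than the hindered dialkyl ether between two ortho,ortho-disubstituted benzylic carbons, and triethylamine takes up HBr so that the acid-labile bridge is not ionised.

**Compound list**

1 | 3,5-bis(benzyloxy)phenol | Oc1cc(OCc2ccccc2)cc(OCc2ccccc2)c1 | starting material
2 | 1-(allyloxy)-3,5-bis(benzyloxy)benzene | C=CCOc1cc(OCc2ccccc2)cc(OCc2ccccc2)c1 | intermediate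
3 | 2-allyl-3,5-bis(benzyloxy)phenol | C=CCc1c(O)cc(OCc2ccccc2)cc1OCc1ccccc1 | intermediate
4 | 3,4-bis(benzyloxy)benzoic acid | OC(=O)c1ccc(OCc2ccccc2)c(OCc2ccccc2)c1 | starting material
5 | 2-allyl-3,5-bis(benzyloxy)phenyl 3,4-bis(benzyloxy)benzoate | C=CCc1c(OC(=O)c2ccc(OCc3ccccc3)c(OCc3ccccc3)c2)cc(OCc2ccccc2)cc1OCc1ccccc1 | intermediate
6 | dichlorotitanium alkylidene of 5, Ti=CH–CH2–aryl (not isolated) | Cl[Ti](Cl)=CCc1c(OC(=O)c2ccc(OCc3ccccc3)c(OCc3ccccc3)c2)cc(OCc2ccccc2)cc1OCc1ccccc1 | intermediate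
7 | 5,7-bis(benzyloxy)-2-[3,4-bis(benzyloxy)phenyl]-4H-chromene | c1ccccc1COc1cc(OCc2ccccc2)c2c(c1)OC(c1ccc(OCc3ccccc3)c(OCc3ccccc3)c1)=CC2 | intermediate
8 | (2S,3S)-flavan-3-yl(isopinocampheyl)borane, tetra-O-benzyl (not isolated) | c1ccccc1COc1cc(OCc2ccccc2)c2c(c1)O[C@H](c1ccc(OCc3ccccc3)c(OCc3ccccc3)c1)[C@@H]([BH][C@@H]3C[C@@H]4C[C@H]([C@H]3C)C4(C)C)C2 | intermediate
9 | (2R,3S)-5,7,3',4'-tetra-O-benzylcatechin (2,3-trans) | c1ccccc1COc1cc(OCc2ccccc2)c2c(c1)O[C@H](c1ccc(OCc3ccccc3)c(OCc3ccccc3)c1)[C@@H](O)C2 | intermediate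
10 | (2R)-5,7,3',4'-tetra-O-benzylflavan-3-one | c1ccccc1COc1cc(OCc2ccccc2)c2c(c1)O[C@H](c1ccc(OCc3ccccc3)c(OCc3ccccc3)c1)C(=O)C2 | intermediate
11 | (2R,3R)-5,7,3',4'-tetra-O-benzylepicatechin (2,3-cis) | c1ccccc1COc1cc(OCc2ccccc2)c2c(c1)O[C@H](c1ccc(OCc3ccccc3)c(OCc3ccccc3)c1)[C@H](O)C2 | intermediate
12 | 4β-(2-ethoxyethoxy)-5,7,3',4'-tetra-O-benzylepicatechin | c1ccccc1COc1cc(OCc2ccccc2)c2c(c1)O[C@H](c1ccc(OCc3ccccc3)c(OCc3ccccc3)c1)[C@H](O)[C@H]2OCCOCC | intermediate
13 | octa-O-benzyl procyanidin B2 (4β→8) | c1ccccc1COc1cc(OCc2ccccc2)c2c(c1)O[C@H](c1ccc(OCc3ccccc3)c(OCc3ccccc3)c1)[C@H](O)[C@H]2c1c(OCc3ccccc3)cc(OCc3ccccc3)c2c1O[C@H](c1ccc(OCc3ccccc3)c(OCc3ccccc3)c1)[C@H](O)C2 | intermediate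
14 | (+)-epicatechin, (2S,3S) | Oc1cc(O)c2c(c1)O[C@@H](c1ccc(O)c(O)c1)[C@@H](O)C2 | starting material
15 | (2S,3S)-5,7,3',4'-tetra-O-benzylepicatechin | c1ccccc1COc1cc(OCc2ccccc2)c2c(c1)O[C@@H](c1ccc(OCc3ccccc3)c(OCc3ccccc3)c1)[C@@H](O)C2 | intermediate
16 | 3-O-TBS ether of 15 | c1ccccc1COc1cc(OCc2ccccc2)c2c(c1)O[C@@H](c1ccc(OCc3ccccc3)c(OCc3ccccc3)c1)[C@@H](O[Si](C)(C)C(C)(C)C)C2 | intermediate
17 | 4-hydroxy derivative of 16, 4-OH trans to O3 | c1ccccc1COc1cc(OCc2ccccc2)c2c(c1)O[C@@H](c1ccc(OCc3ccccc3)c(OCc3ccccc3)c1)[C@@H](O[Si](C)(C)C(C)(C)C)[C@@H]2O | intermediate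
18 | 4-ketone (2,3-cis 3-O-TBS tetra-O-benzyl dihydroflavonol, 2S,3R) | c1ccccc1COc1cc(OCc2ccccc2)c2c(c1)O[C@@H](c1ccc(OCc3ccccc3)c(OCc3ccccc3)c1)[C@@H](O[Si](C)(C)C(C)(C)C)C2=O | intermediate
19 | all-cis 4-ol (2,3-cis, 3,4-cis) | c1ccccc1COc1cc(OCc2ccccc2)c2c(c1)O[C@@H](c1ccc(OCc3ccccc3)c(OCc3ccccc3)c1)[C@@H](O[Si](C)(C)C(C)(C)C)[C@H]2O | intermediate
20 | 6,8-dibromo derivative of 19 | c1ccccc1COc1c(Br)c(OCc2ccccc2)c2c(c1Br)O[C@@H](c1ccc(OCc3ccccc3)c(OCc3ccccc3)c1)[C@@H](O[Si](C)(C)C(C)(C)C)[C@H]2O | intermediate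
21 | protected trimer (dodeca-O-benzyl, dibromo, lower 3-O-TBS) | c1ccccc1COc1cc(OCc2ccccc2)c2c(c1)O[C@H](c1ccc(OCc3ccccc3)c(OCc3ccccc3)c1)[C@H](O)[C@H]2c1c(OCc3ccccc3)cc(OCc3ccccc3)c2c1O[C@H](c1ccc(OCc3ccccc3)c(OCc3ccccc3)c1)[C@H](O)[C@H]2O[C@H]1c2c(OCc3ccccc3)c(Br)c(OCc3ccccc3)c(Br)c2O[C@@H](c2ccc(OCc3ccccc3)c(OCc3ccccc3)c2)[C@H]1O[Si](C)(C)C(C)(C)C | intermediate
22 | desilylated protected trimer (dodeca-O-benzyl, dibromo) | c1ccccc1COc1cc(OCc2ccccc2)c2c(c1)O[C@H](c1ccc(OCc3ccccc3)c(OCc3ccccc3)c1)[C@H](O)[C@H]2c1c(OCc3ccccc3)cc(OCc3ccccc3)c2c1O[C@H](c1ccc(OCc3ccccc3)c(OCc3ccccc3)c1)[C@H](O)[C@H]2O[C@H]1c2c(OCc3ccccc3)c(Br)c(OCc3ccccc3)c(Br)c2O[C@@H](c2ccc(OCc3ccccc3)c(OCc3ccccc3)c2)[C@H]1O | intermediate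
23 | CNP0310719.1 | Oc1cc(O)c2c(c1)O[C@H](c1ccc(O)c(O)c1)[C@H](O)[C@H]2c1c(O)cc(O)c2c1O[C@H](c1ccc(O)c(O)c1)[C@H](O)[C@H]2O[C@H]1c2c(O)cc(O)cc2O[C@@H](c2ccc(O)c(O)c2)[C@H]1O | target

**Step count.** Total: 18 steps. Longest linear sequence: 12 steps (steps 1–9, then 16–18); the lower-unit branch has 6 steps before the union.

**Steps most likely to fail**

Step 16. Capture of the C4 cation by the hindered secondary alcohol may be slower than its return to the DDQ adduct and over-oxidation of the new ether. The fallback separates oxidation from C–O bond formation and sets out from 13. DDQ with excess 2-ethoxyethanol in CH2Cl2 should give the 4β-(2-ethoxyethoxy) dimer F1, since a small primary alcohol traps the cation as in step 8. Exchange with 2-mercaptobenzothiazole and BF3·OEt2 at −78 °C gives the 4β-(benzothiazol-2-ylthio) dimer F2. AgBF4 with 2,6-di-tert-butylpyridine and 4 Å molecular sieves in CH2Cl2/THF at 0 °C then activates the thioether irreversibly and without acid in the presence of 20, and the route is rejoined at 21.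

Step 18. Hydrogenolysis of the two benzylic C4–O bonds of the ether bridge may compete with removal of the benzyl groups. The fallback exchanges the benzyl groups before the bridge is made, so that no reduction follows it; it sets out from 13 and from 18. From 13, H2 with Pd(OH)2/C gives procyanidin B2 F3, and TBSCl with imidazole in DMF silylates its eight phenols to the octa-O-TBS dimer F4. From 18, the same hydrogenolysis (the aryl ketone survives) gives the 3-O-TBS tetraphenol ketone F5, Ac2O in pyridine gives the tetraacetate ketone F6, and Zn(BH4)2 in ether at −20 °C gives the all-cis tetraacetate 4-ol F7. The acetylated ring A of F7 is inert to DDQ and not nucleophilic at carbon. DDQ coupling of F4 with F7 as in step 16 gives the silyl- and acetyl-protected trimer F8. TBAF in THF followed by NH4OAc in aqueous methanol under argon removes all silyl and acetyl groups and arrives at 23.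

Step 4. Ethylidenation of the ester carbonyl may outrun alkene exchange and leave an acyclic enol ether that the titanium reagent does not close. The fallback separates the two events and sets out from 5. Takai methylenation (CH2Br2, Zn, TiCl4, TMEDA, THF) gives the 1-arylvinyl aryl ether F9. Ring-closing metathesis with the second-generation Grubbs catalyst (RuCl2(=CHPh)(H2IMes)(PCy3)) in toluene at 80 °C rejoins the route at 7.

**Further compounds**

F1 | step 16 | octa-O-benzyl procyanidin B2 with 4β-(2-ethoxyethoxy) group on the lower unit | c1ccccc1COc1cc(OCc2ccccc2)c2c(c1)O[C@H](c1ccc(OCc3ccccc3)c(OCc3ccccc3)c1)[C@H](O)[C@H]2c1c(OCc3ccccc3)cc(OCc3ccccc3)c2c1O[C@H](c1ccc(OCc3ccccc3)c(OCc3ccccc3)c1)[C@H](O)[C@H]2OCCOCC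
F2 | step 16 | octa-O-benzyl procyanidin B2 with 4β-(benzothiazol-2-ylthio) group on the lower unit | c1ccccc1COc1cc(OCc2ccccc2)c2c(c1)O[C@H](c1ccc(OCc3ccccc3)c(OCc3ccccc3)c1)[C@H](O)[C@H]2c1c(OCc3ccccc3)cc(OCc3ccccc3)c2c1O[C@H](c1ccc(OCc3ccccc3)c(OCc3ccccc3)c1)[C@H](O)[C@H]2Sc1nc2ccccc2s1
F3 | step 18 | procyanidin B2 | Oc1cc(O)c2c(c1)O[C@H](c1ccc(O)c(O)c1)[C@H](O)[C@H]2c1c(O)cc(O)c2c1O[C@H](c1ccc(O)c(O)c1)[C@H](O)C2
F4 | step 18 | octa-O-TBS (phenolic) procyanidin B2 | CC(C)(C)[Si](C)(C)Oc1cc(O[Si](C)(C)C(C)(C)C)c2c(c1)O[C@H](c1ccc(O[Si](C)(C)C(C)(C)C)c(O[Si](C)(C)C(C)(C)C)c1)[C@H](O)[C@H]2c1c(O[Si](C)(C)C(C)(C)C)cc(O[Si](C)(C)C(C)(C)C)c2c1O[C@H](c1ccc(O[Si](C)(C)C(C)(C)C)c(O[Si](C)(C)C(C)(C)C)c1)[C@H](O)C2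
F5 | step 18 | (2S,3R)-3-O-TBS-5,7,3',4'-tetrahydroxyflavan-3-ol-4-one (2,3-cis) | Oc1cc(O)c2c(c1)O[C@@H](c1ccc(O)c(O)c1)[C@@H](O[Si](C)(C)C(C)(C)C)C2=O
F6 | step 18 | tetraacetate of F5 | CC(=O)Oc1cc(OC(C)=O)c2c(c1)O[C@@H](c1ccc(OC(C)=O)c(OC(C)=O)c1)[C@@H](O[Si](C)(C)C(C)(C)C)C2=O
F7 | step 18 | all-cis 4-ol from F6 (tetraacetate, 3-O-TBS) | CC(=O)Oc1cc(OC(C)=O)c2c(c1)O[C@@H](c1ccc(OC(C)=O)c(OC(C)=O)c1)[C@@H](O[Si](C)(C)C(C)(C)C)[C@H]2O
F8 | step 18 | trimer with eight phenolic TBS groups on the upper and middle units and tetraacetate 3-O-TBS lower unit | CC(C)(C)[Si](C)(C)Oc1cc(O[Si](C)(C)C(C)(C)C)c2c(c1)O[C@H](c1ccc(O[Si](C)(C)C(C)(C)C)c(O[Si](C)(C)C(C)(C)C)c1)[C@H](O)[C@H]2c1c(O[Si](C)(C)C(C)(C)C)cc(O[Si](C)(C)C(C)(C)C)c2c1O[C@H](c1ccc(O[Si](C)(C)C(C)(C)C)c(O[Si](C)(C)C(C)(C)C)c1)[C@H](O)[C@H]2O[C@H]1c2c(OC(C)=O)cc(OC(C)=O)cc2O[C@@H](c2ccc(OC(C)=O)c(OC(C)=O)c2)[C@H]1O[Si](C)(C)C(C)(C)C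
F9 | step 4 | 2-allyl-3,5-bis(benzyloxy)phenyl 1-[3,4-bis(benzyloxy)phenyl]vinyl ether | C=CCc1c(OC(=C)c2ccc(OCc3ccccc3)c(OCc3ccccc3)c2)cc(OCc2ccccc2)cc1OCc1ccccc1
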